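The data are calculated with constants of no real substance, and the scatter is random.

**The easy subtraction.** Take [target] and [side product] away from what was charged, and what remains is what I call the pool: material not yet finished, whether free or hidden in a form the readings do not show.

- ash: starting material 20 mM (in portions, 4); reagent 24 mM; the very flask that is asked about, followed so far; portions every 20 min
- flask: starting material 20 mM (in portions, 4); reagent 24.0 mM; time 15 h; the portions of starting material follow each other after 20 min, the first at the start

ash run (percent of the starting material charged)

| time / h | starting material / % | target / % | side product / % |
|---|---|---|---|
| 0.667 | 39 | 3 | 0 |
| 1.33 | 71 | 8 | 2 |
| 2.00 | 57 | 13 | 0 |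
| 2.50 | 50 | 16 | 1 |

(each reading ± 1.5 percentage points)

- percent here means starting material units held: one side product counts as two
- the reaction counts as stopped when no species that holds the starting material changes by six tenths of a point or more over the second half of the time
- a reading of starting material is of its free form alone

- why nothing more happens at 15 h, or that something still does (the reagent has run out first / it is still moving / forward and back rates have come level / all of the starting material has reacted)
- part of the starting material gone at 15 h
- the target standing at 15 h, as a percentage of the starting material charged
- the side product standing at 15 h, as a percentage of the starting material charged

**The time constant.** The last portion goes in at 60.0 min, so from then on nothing enters the pool. In the ash run, which is this flask followed so far, the pool stands at 90.0% at 1.33 h and at 83.0% at 2.50 h. Treat it as a tank with a first-order outlet. The drain time constant, the time in which the pool falls by a factor of e, is then 14.4 h. This is a rough figure, since each reading scatters by 1.5 percentage points.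

**The question reversed.** What would stopping take? The flask counts as stopped if no species holding starting material changes by 0.6 points or more between 7.50 h and 15 h. A pool stopping by emptying must therefore be down to 0.6 points by 7.50 h, and that asks for a time constant of 1.01 h. You have 14.4 h, which is far longer. At that pace the pool loses 24 points over the second half and keeps 34.9% at 15 h. So my own reckoning is that this flask is still moving.

**The forecast.** The forecast says it is still moving, with 77% gone, 58% target and 2% side product, and it puts the pool at “about 40–45 by 15 h”, not my 34.9%.

**The flask.** The flask gives it is still moving, with 87.7% of the starting material gone, 39.1% target and 27.1% side product.

    starting material + reagent ⇌ intermediate A (K = 31.0 /M, k = 19.0 /M/h)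
    intermediate A → target (k = 0.840 /h)
    starting material + reagent ⇌ intermediate B (K = 130 /M, k = 8.10 /M/h)
    starting material + target → side product (k = 6.50 /M/h)
    2 reagent → self-condensation product (k = 0.940 /M/h)

**A longer wait.** At 15 h the pool is 33.7%, against my 34.9%. Now leave the same flask until 25 h. The same time constant gives 17.5%, but that flask holds 22.4%, more than reckoned. Between the two times the pool therefore drained with a time constant of 24.3 h, longer than 14.4 h. Of what remains in that flask at 25 h, starting material is 7.60% and intermediate B is 14.2%.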